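**Retrosynthetic overview**
- The target is reached by acetylation of the macrocyclic C3 alcohol; the ten-membered carbocycle is closed last, at C2–C3, by a Ni/Cr-mediated (Nozaki–Hiyama–Kishi) macrocyclisation of an E-iodoalkene onto a Z-enal.
- The seco compound comes from a chromium-mediated Barbier allylation (C7–C8) of the fragment A aldehyde with the fragment B bromomethyl butenolide, which also turns the butenolide into the trans α-methylene-γ-lactone.
- Fragment A (C8–C10, C1, C2, C14): Sharpless epoxidation of methallyl alcohol, vinyl cuprate opening, Takai olefination, alkene cleavage.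
- Fragment B (C3–C7, C11–C13, C15): Z-iodoalkene from propargyl alcohol plus an alkynyl Weinreb amide gives an ynone; asymmetric transfer hydrogenation, directed hydroalumination/iodination and carbonylative lactonisation follow.
- Ring order: lactone ring first (step 13), ten-membered carbocycle last (step 19).

Atom labels C1–C15 are the germacrane numbering of the target (ring C1–C10, lactone O on C6, C12 carbonyl, C13 methylene, C14 methyl on C10, C15 methyl on C4).

Assumption: the target is read as (1E,3S,4Z,6S,7S,8R,10R)-3-acetoxy-8-angeloyloxy-10-hydroxygermacra-1,4,11(13)-trien-12,6-olide, and the ring closure of step 19 is taken to give the 3S carbinol under substrate control (the opposite outcome is covered by a fallback).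

**Fragment A**

Step 1
Reactants: 1 2-methylprop-2-en-1-ol
Product: 2 [(2S)-2-methyloxiran-2-yl]methanol
Conditions: Ti(OiPr)4 (5 mol %), L-(+)-diisopropyl tartrate (6 mol %), tBuOOH (anhydrous), 4 Å MS, CH2Cl2, −20 °C
Reagents that add atoms: tert-butyl hydroperoxide, CC(C)(C)OO
Why: Catalytic Sharpless asymmetric epoxidation, in which the titanium–L-(+)-tartrate complex delivers oxygen to the alkene face that gives the 2S epoxide (the sense that gives (S)-glycidol from allyl alcohol), setting the future C10.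

Step 2
Reactants: 2 [(2S)-2-methyloxiran-2-yl]methanol
Product: 3 (2R)-2-methylpent-4-ene-1,2-diol
Conditions: CH2=CHMgBr (3 equiv), CuI (10 mol %), THF, −40 → 0 °C; aq NH4Cl
Reagents that add atoms: vinylmagnesium bromide, C=C[Mg]Br
Why: Copper-catalysed Grignard opening of the epoxide (SN2) at its unsubstituted CH2 terminus leaves the C–O bond at the quaternary carbon untouched, so C10 is retained (the descriptor becomes R only through CIP priorities) and a Payne shift would be degenerate.

Step 3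
Reactants: 3 (2R)-2-methylpent-4-ene-1,2-diol
Product: 4 (2R)-2-methyl-1,2-bis(triethylsilyloxy)pent-4-ene
Conditions: Et3SiOTf (2.4 equiv), 2,6-lutidine, CH2Cl2, −78 → 0 °C
Reagents that add atoms: triethylsilyl trifluoromethanesulfonate, CC[Si](CC)(CC)OS(=O)(=O)C(F)(F)F
Why: Silyl triflate silylation is reactive enough to cap the tertiary as well as the primary hydroxyl, giving a tertiary ether that lasts until step 17.

Step 4
Reactants: 4 (2R)-2-methyl-1,2-bis(triethylsilyloxy)pent-4-ene
Product: 5 (2R)-2-methyl-2-(triethylsilyloxy)pent-4-enal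
Conditions: (COCl)2, DMSO, CH2Cl2, −78 → −30 °C; then Et3N, −78 → 0 °C
Reagents that add atoms: none
Why: Swern oxidation, in which the activated DMSO reagent cleaves the primary triethylsilyl ether in situ and oxidises it to the aldehyde while the hindered tertiary silyl ether is inert; the α-carbon is quaternary and cannot epimerise.

Step 5
Reactants: 5 (2R)-2-methyl-2-(triethylsilyloxy)pent-4-enal
Product: 6 (1E,3R)-1-iodo-3-methyl-3-(triethylsilyloxy)hexa-1,5-diene
Conditions: CrCl2 (6 equiv), CHI3 (2 equiv), 1,4-dioxane/THF 6:1, 0 °C → rt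
Reagents that add atoms: iodoform, IC(I)I
Why: Takai olefination, in which the geminal dichromium species from CHI3 adds to the non-enolisable aldehyde and eliminates to give the E iodoalkene (C1=C2).

Step 6
Reactants: 6 (1E,3R)-1-iodo-3-methyl-3-(triethylsilyloxy)hexa-1,5-diene
Product: 8 (3R,4E)-5-iodo-3-methyl-3-(triethylsilyloxy)pent-4-enal, via iodo diol 7 (not isolated)
Conditions: OsO4 (2 mol %), NaIO4 (4 equiv), 2,6-lutidine, 1,4-dioxane/H2O 3:1, rt
Reagents that add atoms: osmium tetroxide (oxygen carrier), O=[Os](=O)(=O)=O; sodium periodate (terminal oxidant), [Na+].[O-]I(=O)(=O)=O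
Why: Lemieux–Johnson oxidation, in which OsO4 dihydroxylates the monosubstituted terminal alkene much faster than the hindered, electron-poor iodoalkene and periodate cleaves the diol to the C8 aldehyde without touching C10.

**Fragment B**

Step 7
Reactants: 9 prop-2-yn-1-ol
Product: 11 (2Z)-3-iodo-2-methylprop-2-en-1-ol, via Z-alkenylmagnesium chelate 10 (not isolated)
Conditions: MeMgBr (2.5 equiv), CuI (10 mol %), THF, −10 °C → rt; then I2, −10 °C
Reagents that add atoms: methylmagnesium bromide, C[Mg]Br; iodine, II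
Why: Copper-catalysed anti-carbomagnesiation of the propargylic alkoxide puts methyl on C4 and magnesium on C5 inside a five-membered chelate, and iodinolysis with retention gives only the Z iodide, which fixes the 4Z alkene.

Step 8
Reactants: 11 (2Z)-3-iodo-2-methylprop-2-en-1-ol
Product: 12 tert-butyl{[(2Z)-3-iodo-2-methylprop-2-en-1-yl]oxy}diphenylsilane
Conditions: tBuPh2SiCl, imidazole, CH2Cl2, 0 °C → rt
Reagents that add atoms: tert-butylchlorodiphenylsilane, CC(C)(C)[Si](Cl)(c1ccccc1)c1ccccc1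
Why: Standard silylation of the primary alcohol, the bulky diphenylsilyl ether being chosen to resist O-to-C silyl migration in step 10 and the bromination of step 14.

Step 9
Reactants: 13 tert-butyldimethyl(prop-2-yn-1-yloxy)silane
Product: 15 4-(tert-butyldimethylsilyloxy)-N-methoxy-N-methylbut-2-ynamide, via lithium acetylide 14 (not isolated)
Conditions: nBuLi, THF, −78 °C; then ClC(O)N(OMe)Me, −78 → 0 °C
Reagents that add atoms: N-methoxy-N-methylcarbamoyl chloride, CON(C)C(Cl)=O
Why: Deprotonation of the terminal alkyne and nucleophilic acyl substitution on the carbamoyl chloride give the Weinreb ynamide, whose carbonyl carbon becomes C6.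

Step 10
Reactants: 12 tert-butyl{[(2Z)-3-iodo-2-methylprop-2-en-1-yl]oxy}diphenylsilane; 15 4-(tert-butyldimethylsilyloxy)-N-methoxy-N-methylbut-2-ynamide
Product: 17 (5Z)-1-(tert-butyldimethylsilyloxy)-7-(tert-butyldiphenylsilyloxy)-6-methylhept-5-en-2-yn-4-one, via Z-alkenyllithium 16 (not isolated)
Conditions: 12, tBuLi (2.0 equiv), Et2O, −78 °C; then 15, −78 → −40 °C; aq NH4Cl
Reagents that add atoms: none
Why: Iodine–lithium exchange proceeds with retention of the Z geometry at −78 °C, and the Weinreb amide gives a chelated tetrahedral adduct that collapses to the ketone only on work-up, so there is no over-addition.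

Step 11
Reactants: 17 (5Z)-1-(tert-butyldimethylsilyloxy)-7-(tert-butyldiphenylsilyloxy)-6-methylhept-5-en-2-yn-4-one
Product: 18 (4S,5Z)-1-(tert-butyldimethylsilyloxy)-7-(tert-butyldiphenylsilyloxy)-6-methylhept-5-en-2-yn-4-ol
Conditions: Ru[(S,S)-TsNCHPhCHPhNH](p-cymene) (1 mol %), iPrOH, 25 °C
Reagents that add atoms: none
Why: Noyori asymmetric transfer hydrogenation of an α,β-acetylenic ketone reduces only C=O, and with the S,S ligand the alkynyl group takes the site normally occupied by aryl, so hydride adds to give the 4S alcohol (the future C6).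

Step 12
Reactants: 18 (4S,5Z)-1-(tert-butyldimethylsilyloxy)-7-(tert-butyldiphenylsilyloxy)-6-methylhept-5-en-2-yn-4-ol
Product: 20 (2Z,4S,5Z)-1-(tert-butyldimethylsilyloxy)-7-(tert-butyldiphenylsilyloxy)-2-iodo-6-methylhepta-2,5-dien-4-ol, via cyclic alkenylalanate 19 (not isolated)
Conditions: NaAlH2(OCH2CH2OMe)2 (1.5 equiv), THF, −20 → 0 °C; EtOAc; then I2, −78 → −20 °C
Reagents that add atoms: iodine, II
Why: Hydroxyl-directed trans-hydroalumination delivers hydride to the proximal alkyne carbon and leaves aluminium on the distal carbon cis to the carbinol, so iodinolysis with retention gives the Z γ-iodo allylic alcohol, the silyl ether being too poor a leaving group to eliminate to an allene at low temperature.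

Step 13
Reactants: 20 (2Z,4S,5Z)-1-(tert-butyldimethylsilyloxy)-7-(tert-butyldiphenylsilyloxy)-2-iodo-6-methylhepta-2,5-dien-4-ol
Product: 21 (5S)-3-[(tert-butyldimethylsilyloxy)methyl]-5-[(1Z)-3-(tert-butyldiphenylsilyloxy)-2-methylprop-1-en-1-yl]furan-2(5H)-one
Conditions: PdCl2(PPh3)2 (5 mol %), CO (1 atm), K2CO3 (1.5 equiv), THF, rt
Reagents that add atoms: carbon monoxide, [C-]#[O+]
Why: Palladium-catalysed carbonylative lactonisation (oxidative addition of zerovalent palladium to the C–I bond with retention, CO insertion, capture of the acylpalladium by the cis hydroxyl) closes the lactone ring without touching the C6–O bond.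

Step 14
Reactants: 21 (5S)-3-[(tert-butyldimethylsilyloxy)methyl]-5-[(1Z)-3-(tert-butyldiphenylsilyloxy)-2-methylprop-1-en-1-yl]furan-2(5H)-one
Product: 22 (5S)-3-(bromomethyl)-5-[(1Z)-3-(tert-butyldiphenylsilyloxy)-2-methylprop-1-en-1-yl]furan-2(5H)-one
Conditions: Ph3PBr2 (1.2 equiv), CH2Cl2, 0 °C → rt
Reagents that add atoms: dibromotriphenylphosphorane, BrP(Br)(c1ccccc1)(c1ccccc1)c1ccccc1
Why: Dibromotriphenylphosphorane converts a primary allylic tert-butyldimethylsilyl ether directly into the bromide (alkoxyphosphonium formation, then SN2 by bromide), the bulkier tert-butyldiphenylsilyl ether reacting much more slowly.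

**Fragment union and endgame**

Step 15
Reactants: 22 (5S)-3-(bromomethyl)-5-[(1Z)-3-(tert-butyldiphenylsilyloxy)-2-methylprop-1-en-1-yl]furan-2(5H)-one; 8 (3R,4E)-5-iodo-3-methyl-3-(triethylsilyloxy)pent-4-enal
Product: 24 (4S,5S)-5-[(1Z)-3-(tert-butyldiphenylsilyloxy)-2-methylprop-1-en-1-yl]-4-[(1R,3R,4E)-1-hydroxy-5-iodo-3-methyl-3-(triethylsilyloxy)pent-4-en-1-yl]-3-methylideneoxolan-2-one, via allylchromium dichloride 23 (not isolated)
Conditions: CrCl2 (4 equiv), THF, 0 °C → rt (22 added slowly to 8 and CrCl2)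
Reagents that add atoms: none
Why: Chromium-mediated Barbier (Nozaki–Hiyama) allylation, in which the allylchromium adds through its γ-carbon in a chair Zimmerman–Traxler transition state on the butenolide face opposite the C6 side chain (trans lactone, 7S) and, because the ring holds the γ-substituent trans to CH2Cr as in an E-crotyl reagent, with anti C7/C8 topology (8R); the iodoalkene is inert to CrCl2 without nickel.

Step 16
Reactants: 24 (4S,5S)-5-[(1Z)-3-(tert-butyldiphenylsilyloxy)-2-methylprop-1-en-1-yl]-4-[(1R,3R,4E)-1-hydroxy-5-iodo-3-methyl-3-(triethylsilyloxy)pent-4-en-1-yl]-3-methylideneoxolan-2-one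
Product: 25 (1R,3R,4E)-1-{(2S,3S)-2-[(1Z)-3-(tert-butyldiphenylsilyloxy)-2-methylprop-1-en-1-yl]-4-methylidene-5-oxooxolan-3-yl}-5-iodo-3-methyl-3-(triethylsilyloxy)pent-4-en-1-yl (2Z)-2-methylbut-2-enoate
Conditions: angelic acid, 2,4,6-Cl3C6H2COCl, Et3N, toluene, rt; then 24, toluene, 80 °C
Reagents that add atoms: angelic acid, C/C=C(/C)C(=O)O
Why: Yamaguchi mixed-anhydride esterification, in which the alcohol attacks the unhindered angeloyl carbonyl and the absence of a nucleophilic catalyst avoids Z-to-E isomerisation to the tiglate; C8 is retained.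

Step 17
Reactants: 25 (1R,3R,4E)-1-{(2S,3S)-2-[(1Z)-3-(tert-butyldiphenylsilyloxy)-2-methylprop-1-en-1-yl]-4-methylidene-5-oxooxolan-3-yl}-5-iodo-3-methyl-3-(triethylsilyloxy)pent-4-en-1-yl (2Z)-2-methylbut-2-enoate
Product: 26 (1R,3R,4E)-3-hydroxy-1-{(2S,3S)-2-[(1Z)-3-hydroxy-2-methylprop-1-en-1-yl]-4-methylidene-5-oxooxolan-3-yl}-5-iodo-3-methylpent-4-en-1-yl (2Z)-2-methylbut-2-enoate
Conditions: HF·pyridine, pyridine, THF, 0 °C → rt
Reagents that add atoms: none
Why: Fluoride-driven desilylation (strong Si–F bond) removes both silyl ethers under buffered conditions that leave the esters, the α-methylene lactone and the iodoalkene untouched.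

Step 18
Reactants: 26 (1R,3R,4E)-3-hydroxy-1-{(2S,3S)-2-[(1Z)-3-hydroxy-2-methylprop-1-en-1-yl]-4-methylidene-5-oxooxolan-3-yl}-5-iodo-3-methylpent-4-en-1-yl (2Z)-2-methylbut-2-enoate
Product: 27 (1R,3R,4E)-3-hydroxy-5-iodo-3-methyl-1-{(2S,3S)-4-methylidene-2-[(1Z)-2-methyl-3-oxoprop-1-en-1-yl]-5-oxooxolan-3-yl}pent-4-en-1-yl (2Z)-2-methylbut-2-enoate
Conditions: MnO2 (activated, 20 equiv), CH2Cl2, rt
Reagents that add atoms: none
Why: MnO2 oxidises only allylic alcohols, so the primary Z-allylic alcohol gives the enal while the tertiary C10 hydroxyl cannot react, and the neutral heterogeneous conditions preserve the Z geometry.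

Step 19
Reactants: 27 (1R,3R,4E)-3-hydroxy-5-iodo-3-methyl-1-{(2S,3S)-4-methylidene-2-[(1Z)-2-methyl-3-oxoprop-1-en-1-yl]-5-oxooxolan-3-yl}pent-4-en-1-yl (2Z)-2-methylbut-2-enoate
Product: 29 (1E,3S,4Z,6S,7S,8R,10R)-8-angeloyloxy-3,10-dihydroxygermacra-1,4,11(13)-trien-12,6-olide, via alkenylchromium dichloride 28 (not isolated)
Conditions: CrCl2 (10 equiv), NiCl2 (0.1 equiv), DMSO, 2 mM, rt
Reagents that add atoms: none
Why: Nozaki–Hiyama–Kishi macrocyclisation (nickel-catalysed activation of the iodoalkene with retention of the E geometry, transmetalation to trivalent chromium, chemoselective addition to the aldehyde) forms C2–C3 and closes the ten-membered ring at high dilution, C3 being set under substrate control by attack on the outer face of the s-trans enal, away from the lactone, to give the 3S alcohol.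

Step 20
Reactants: 29 (1E,3S,4Z,6S,7S,8R,10R)-8-angeloyloxy-3,10-dihydroxygermacra-1,4,11(13)-trien-12,6-olide
Product: 30 (1E,3S,4Z,6S,7S,8R,10R)-3-acetoxy-8-angeloyloxy-10-hydroxygermacra-1,4,11(13)-trien-12,6-olide (CNP0181631.2)
Conditions: Ac2O, pyridine, DMAP (cat.), CH2Cl2, 0 °C
Reagents that add atoms: acetic anhydride, CC(=O)OC(C)=O
Why: DMAP-catalysed acylation acetylates the secondary allylic C3 hydroxyl with retention, the tertiary C10 hydroxyl being too hindered to react at 0 °C.

**Compound list**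

1 | 2-methylprop-2-en-1-ol (methallyl alcohol) | C=C(C)CO | starting material
2 | [(2S)-2-methyloxiran-2-yl]methanol | OC[C@]1(C)OC1 | intermediate
3 | (2R)-2-methylpent-4-ene-1,2-diol | OC[C@](C)(O)CC=C | intermediate
4 | (2R)-2-methyl-1,2-bis(triethylsilyloxy)pent-4-ene | CC[Si](CC)(CC)OC[C@](C)(O[Si](CC)(CC)CC)CC=C | intermediate
5 | (2R)-2-methyl-2-(triethylsilyloxy)pent-4-enal | O=C[C@](C)(O[Si](CC)(CC)CC)CC=C | intermediate
6 | (1E,3R)-1-iodo-3-methyl-3-(triethylsilyloxy)hexa-1,5-diene | I/C=C/[C@](C)(O[Si](CC)(CC)CC)CC=C | intermediate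
7 | (4R,5E)-6-iodo-4-methyl-4-(triethylsilyloxy)hex-5-ene-1,2-diol, both C2 epimers (not isolated) | I/C=C/[C@](C)(O[Si](CC)(CC)CC)CC(O)CO | intermediate
8 | (3R,4E)-5-iodo-3-methyl-3-(triethylsilyloxy)pent-4-enal (fragment A) | I/C=C/[C@](C)(O[Si](CC)(CC)CC)CC=O | intermediate
9 | prop-2-yn-1-ol | C#CCO | starting material
10 | 4-methyl-2,5-dihydro-1,2-oxamagnesole, the Z-alkenylmagnesium chelate (not isolated) | CC1=C[Mg]OC1 | intermediate
11 | (2Z)-3-iodo-2-methylprop-2-en-1-ol | I/C=C(/C)CO | intermediate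
12 | tert-butyl{[(2Z)-3-iodo-2-methylprop-2-en-1-yl]oxy}diphenylsilane | I/C=C(/C)CO[Si](c1ccccc1)(c1ccccc1)C(C)(C)C | intermediate
13 | tert-butyldimethyl(prop-2-yn-1-yloxy)silane | C#CCO[Si](C)(C)C(C)(C)C | starting material
14 | lithium 3-(tert-butyldimethylsilyloxy)prop-1-yn-1-ide (not isolated) | [Li]C#CCO[Si](C)(C)C(C)(C)C | intermediate
15 | 4-(tert-butyldimethylsilyloxy)-N-methoxy-N-methylbut-2-ynamide | CON(C)C(=O)C#CCO[Si](C)(C)C(C)(C)C | intermediate
16 | [(1Z)-3-(tert-butyldiphenylsilyloxy)-2-methylprop-1-en-1-yl]lithium (not isolated) | [Li]/C=C(/C)CO[Si](c1ccccc1)(c1ccccc1)C(C)(C)C | intermediate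
17 | (5Z)-1-(tert-butyldimethylsilyloxy)-7-(tert-butyldiphenylsilyloxy)-6-methylhept-5-en-2-yn-4-one | CC(C)(C)[Si](C)(C)OCC#CC(=O)/C=C(/C)CO[Si](c1ccccc1)(c1ccccc1)C(C)(C)C | intermediate
18 | (4S,5Z)-1-(tert-butyldimethylsilyloxy)-7-(tert-butyldiphenylsilyloxy)-6-methylhept-5-en-2-yn-4-ol | CC(C)(C)[Si](C)(C)OCC#C[C@@H](O)/C=C(/C)CO[Si](c1ccccc1)(c1ccccc1)C(C)(C)C | intermediate
19 | sodium cyclic alkenyl(alkoxy)bis(2-methoxyethoxy)aluminate of 18, ring Al–O–C6–C7=C11 (not isolated) | [Na+].COCCO[Al-]1(OCCOC)O[C@@H](/C=C(/C)CO[Si](c2ccccc2)(c2ccccc2)C(C)(C)C)C=C1CO[Si](C)(C)C(C)(C)C | intermediate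
20 | (2Z,4S,5Z)-1-(tert-butyldimethylsilyloxy)-7-(tert-butyldiphenylsilyloxy)-2-iodo-6-methylhepta-2,5-dien-4-ol | CC(C)(C)[Si](C)(C)OC/C(I)=C/[C@@H](O)/C=C(/C)CO[Si](c1ccccc1)(c1ccccc1)C(C)(C)C | intermediate
21 | (5S)-3-[(tert-butyldimethylsilyloxy)methyl]-5-[(1Z)-3-(tert-butyldiphenylsilyloxy)-2-methylprop-1-en-1-yl]furan-2(5H)-one | O=C1O[C@@H](/C=C(/C)CO[Si](c2ccccc2)(c2ccccc2)C(C)(C)C)C=C1CO[Si](C)(C)C(C)(C)C | intermediate
22 | (5S)-3-(bromomethyl)-5-[(1Z)-3-(tert-butyldiphenylsilyloxy)-2-methylprop-1-en-1-yl]furan-2(5H)-one (fragment B) | O=C1O[C@@H](/C=C(/C)CO[Si](c2ccccc2)(c2ccccc2)C(C)(C)C)C=C1CBr | intermediate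
23 | allylchromium dichloride derived from 22 (not isolated) | O=C1O[C@@H](/C=C(/C)CO[Si](c2ccccc2)(c2ccccc2)C(C)(C)C)C=C1C[Cr](Cl)Cl | intermediate
24 | (4S,5S)-5-[(1Z)-3-(tert-butyldiphenylsilyloxy)-2-methylprop-1-en-1-yl]-4-[(1R,3R,4E)-1-hydroxy-5-iodo-3-methyl-3-(triethylsilyloxy)pent-4-en-1-yl]-3-methylideneoxolan-2-one | C=C1C(=O)O[C@@H](/C=C(/C)CO[Si](c2ccccc2)(c2ccccc2)C(C)(C)C)[C@@H]1[C@H](O)C[C@@](C)(O[Si](CC)(CC)CC)/C=C/I | intermediate
25 | C8 angelate of 24: (1R,3R,4E)-1-{(2S,3S)-2-[(1Z)-3-(tert-butyldiphenylsilyloxy)-2-methylprop-1-en-1-yl]-4-methylidene-5-oxooxolan-3-yl}-5-iodo-3-methyl-3-(triethylsilyloxy)pent-4-en-1-yl (2Z)-2-methylbut-2-enoate | C=C1C(=O)O[C@@H](/C=C(/C)CO[Si](c2ccccc2)(c2ccccc2)C(C)(C)C)[C@@H]1[C@H](OC(=O)/C(C)=C\C)C[C@@](C)(O[Si](CC)(CC)CC)/C=C/I | intermediate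
26 | (1R,3R,4E)-3-hydroxy-1-{(2S,3S)-2-[(1Z)-3-hydroxy-2-methylprop-1-en-1-yl]-4-methylidene-5-oxooxolan-3-yl}-5-iodo-3-methylpent-4-en-1-yl (2Z)-2-methylbut-2-enoate | C=C1C(=O)O[C@@H](/C=C(/C)CO)[C@@H]1[C@H](OC(=O)/C(C)=C\C)C[C@@](C)(O)/C=C/I | intermediate
27 | (1R,3R,4E)-3-hydroxy-5-iodo-3-methyl-1-{(2S,3S)-4-methylidene-2-[(1Z)-2-methyl-3-oxoprop-1-en-1-yl]-5-oxooxolan-3-yl}pent-4-en-1-yl (2Z)-2-methylbut-2-enoate | C=C1C(=O)O[C@@H](/C=C(/C)C=O)[C@@H]1[C@H](OC(=O)/C(C)=C\C)C[C@@](C)(O)/C=C/I | intermediate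
28 | alkenylchromium dichloride derived from 27, Cr on C2 (not isolated) | C=C1C(=O)O[C@@H](/C=C(/C)C=O)[C@@H]1[C@H](OC(=O)/C(C)=C\C)C[C@@](C)(O)/C=C/[Cr](Cl)Cl | intermediate
29 | (1E,3S,4Z,6S,7S,8R,10R)-8-angeloyloxy-3,10-dihydroxygermacra-1,4,11(13)-trien-12,6-olide | C=C1C(=O)O[C@H]2/C=C(/C)[C@@H](O)/C=C/[C@](C)(O)C[C@@H](OC(=O)/C(C)=C\C)[C@H]12 | intermediate
30 | (1E,3S,4Z,6S,7S,8R,10R)-3-acetoxy-8-angeloyloxy-10-hydroxygermacra-1,4,11(13)-trien-12,6-olide (CNP0181631.2) | C=C1C(=O)O[C@H]2/C=C(/C)[C@@H](OC(C)=O)/C=C/[C@](C)(O)C[C@@H](OC(=O)/C(C)=C\C)[C@H]12 | target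

**Step count**

Total steps: 20. Longest linear sequence: 13 (steps 7, 8 and 10–20, from prop-2-yn-1-ol 9), which is 0.65 of the total.

**Three steps most likely to fail, with fallbacks**

Step 19 (macrocyclisation). The ten-membered ring is strained and the C3 configuration rests on substrate control that cannot be predicted with confidence. If closure of 27 gives mainly the C3 epimer, (1E,3R,4Z,6S,7S,8R,10R)-8-angeloyloxy-3,10-dihydroxygermacra-1,4,11(13)-trien-12,6-olide F1, the fallback sets out from 27 through F1. F1 is esterified with acetic acid under Mitsunobu conditions (PPh3, diisopropyl azodicarboxylate, THF, 0 °C), which installs the acetate with inversion at C3 and comes back to the route at 30. Any 29 formed alongside is acetylated as in step 20.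

Step 15 (fragment union). The C7/C8 topology depends on a closed chair transition state; an open transition state would give the syn alcohol. If the allylation of 8 with 22 gives mainly the C8 epimer, (4S,5S)-5-[(1Z)-3-(tert-butyldiphenylsilyloxy)-2-methylprop-1-en-1-yl]-4-[(1S,3R,4E)-1-hydroxy-5-iodo-3-methyl-3-(triethylsilyloxy)pent-4-en-1-yl]-3-methylideneoxolan-2-one F2, the fallback sets out from 22 and 8 through F2. F2 is esterified with angelic acid under Mitsunobu conditions (PPh3, diisopropyl azodicarboxylate, toluene, 0 °C → rt), which inverts C8 and installs the angelate in one operation, coming back at 25.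

Step 11 (asymmetric reduction). The ruthenium catalyst must tell the alkynyl from the alkenyl substituent of a cross-conjugated ketone, and conjugate reduction is possible. The fallback sets the carbinol by C–C bond formation instead. Setting out from 12, iodine–lithium exchange (tBuLi, Et2O, −78 °C) and formylation with DMF give (2Z)-4-(tert-butyldiphenylsilyloxy)-3-methylbut-2-enal F3. Zinc–ProPhenol-catalysed addition of alkyne 13 to F3 (Me2Zn, ProPhenol ligand antipode matched to the 4S product, toluene, 0 °C) gives the propargylic alcohol directly and comes back at 18, bypassing 15 and 17.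

**Further compounds**

F1 | step 19 | (1E,3R,4Z,6S,7S,8R,10R)-8-angeloyloxy-3,10-dihydroxygermacra-1,4,11(13)-trien-12,6-olide | C=C1C(=O)O[C@H]2/C=C(/C)[C@H](O)/C=C/[C@](C)(O)C[C@@H](OC(=O)/C(C)=C\C)[C@H]12
F2 | step 15 | (4S,5S)-5-[(1Z)-3-(tert-butyldiphenylsilyloxy)-2-methylprop-1-en-1-yl]-4-[(1S,3R,4E)-1-hydroxy-5-iodo-3-methyl-3-(triethylsilyloxy)pent-4-en-1-yl]-3-methylideneoxolan-2-one | C=C1C(=O)O[C@@H](/C=C(/C)CO[Si](c2ccccc2)(c2ccccc2)C(C)(C)C)[C@@H]1[C@@H](O)C[C@@](C)(O[Si](CC)(CC)CC)/C=C/I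
F3 | step 11 | (2Z)-4-(tert-butyldiphenylsilyloxy)-3-methylbut-2-enal | O=C/C=C(/C)CO[Si](c1ccccc1)(c1ccccc1)C(C)(C)C
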